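## Retrosynthetic overview
1. Remove the tert-butyl ester and the two MOM ethers with acid, then disconnect the C7 aryl ester. This leaves the tertiary 7-hydroxy azaphilone and bis-MOM orsellinoyl chloride.
2. The (R)-7-hydroxy-7-methyl-6,8-dione comes from enantioselective Cu/sparteine/O2 C7-hydroxylation of the 8-hydroxy-7-methyl-6H-isochromen-6-one. The pyran ring is therefore built before the quaternary stereocentre.
3. That isochromenone comes from Ag(I)-catalysed 6-endo cycloisomerisation of an o-alkynylbenzaldehyde.
4. The o-alkynylbenzaldehyde comes from Sonogashira coupling of 2,4-dihydroxy-6-iodo-3-methylbenzaldehyde with tert-butyl (E)-pent-2-en-4-ynoate. The aryl iodide is made from 2,6-dimethoxytoluene by formylation, directed ortho-iodination and demethylation.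
5. Ring order: the benzene ring is commercial, the pyran is formed next, and the carbocycle is dearomatised to the dienedione with the C7 stereocentre last.

Assumptions: the target has (R) at C7 (derived from the SMILES), and (−)-sparteine is assumed to give (R). 2,6-Dimethoxytoluene, 3-(trimethylsilyl)propynal, tert-butyl (triphenylphosphoranylidene)acetate and orsellinic acid are taken as commercial.

## Route

**Step 1**
Reactants: 1, 2,6-dimethoxytoluene
Product: 2, 2,4-dimethoxy-3-methylbenzaldehyde
Conditions: POCl3, DMF, 0 → 70 °C; then aqueous NaOAc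
Reagents that add atoms: DMF, CN(C)C=O (supplies the CHO carbon)
Why: Vilsmeier formylation occurs ortho to one OMe and para to the other (the only activated position), giving a single regioisomer.

**Step 2**
Reactants: 2
Product: 3, 6-iodo-2,4-dimethoxy-3-methylbenzaldehyde (named as the benzaldehyde with C1 = CHO)
Conditions: (i) Me(H)NCH2CH2NMe2, n-BuLi, THF, −20 °C; (ii) n-BuLi, −20 °C; (iii) I2, −78 °C → rt
Reagents that add atoms: iodine, II
Why: Comins in-situ aminoalkoxide protection of the aldehyde directs ortho-lithiation to the only free position ortho to the CHO (C6, flanked by neither OMe). Iodination follows, and workup regenerates the aldehyde.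

**Step 3**
Reactants: 3
Product: 4, 2,4-dihydroxy-6-iodo-3-methylbenzaldehyde
Conditions: BBr3 (4 equiv), CH2Cl2, −78 °C → rt
Reagents that add atoms: none
Why: BBr3 O-demethylation cleaves both aryl methyl ethers. The aryl iodide and the aldehyde survive, and this is done before the acid-sensitive enoate is introduced.

**Step 4**
Reactants: 5, 3-(trimethylsilyl)propynal; 6, tert-butyl (triphenylphosphoranylidene)acetate
Product: 7, tert-butyl (E)-5-(trimethylsilyl)pent-2-en-4-ynoate
Conditions: toluene, rt
Reagents that add atoms: none
Why: Wittig olefination with a stabilised ylide gives the (E)-enoate, which fixes the side-chain alkene geometry.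

**Step 5**
Reactants: 7
Product: 8, tert-butyl (E)-pent-2-en-4-ynoate
Conditions: TBAF·AcOH (1:1), THF, 0 °C
Reagents that add atoms: none
Why: buffered fluoride removes the C-silyl group without attacking the enoate or the tert-butyl ester.

**Step 6**
Reactants: 4; 8
Product: 9, tert-butyl (E)-5-(2-formyl-3,5-dihydroxy-4-methylphenyl)pent-2-en-4-ynoate
Conditions: Pd(PPh3)2Cl2 (5 mol %), CuI (10 mol %), Et3N, DMF, rt
Reagents that add atoms: none
Why: Sonogashira coupling at the aryl iodide tolerates free phenols and the aldehyde, and the alkyne is installed ortho to the CHO.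

**Step 7**
Reactants: 9
Product: 10, tert-butyl (E)-3-(8-hydroxy-7-methyl-6-oxo-6H-isochromen-3-yl)acrylate
Conditions: AgOTf (5 mol %), CH2Cl2, rt
Reagents that add atoms: none
Why: Ag(I) activates the alkyne and the aldehyde oxygen attacks 6-endo to give a 2-benzopyrylium. The phenol OH protonates the vinyl-silver species and the product is the neutral quinoid, an isomer of 9 (C17 H18 O5). This forms the pyran ring.

**Step 8**
Reactants: 10
Product: 11, tert-butyl (E)-3-[(7R)-7-hydroxy-7-methyl-6,8-dioxo-6H-isochromen-3-yl]acrylate
Conditions: CuCl, (−)-sparteine, O2 (1 atm), CH2Cl2, −20 °C → rt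
Reagents that add atoms: oxygen, O=O (becomes the 7-OH)
Why: enantioselective oxidative dearomatisation with a chiral Cu(II)-sparteine/O2 system hydroxylates the nucleophilic C7, which lies between the C6 carbonyl and the C8 enol, and sets the quaternary (R) centre.

**Step 9**
Reactants: 12, orsellinic acid (2,4-dihydroxy-6-methylbenzoic acid)
Product: 13, methoxymethyl 2,4-bis(methoxymethoxy)-6-methylbenzoate
Conditions: MOMCl (3.5 equiv), iPr2NEt, CH2Cl2, 0 °C → rt
Reagents that add atoms: chloromethyl methyl ether, COCCl
Why: alkylation (MOM protection) of the carboxylate and both phenols with acid-labile groups that can later be removed together with the tert-butyl ester.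

**Step 10**
Reactants: 13
Product: 14, 2,4-bis(methoxymethoxy)-6-methylbenzoic acid
Conditions: LiOH, THF/H2O, 40 °C; then pH 4 workup
Reagents that add atoms: lithium hydroxide, [Li+].[OH-]
Why: the activated MOM ester is saponified selectively, and the aryl MOM ethers are base-stable.

**Step 11**
Reactants: 14
Product: 15, 2,4-bis(methoxymethoxy)-6-methylbenzoyl chloride
Conditions: Ghosez reagent, CH2Cl2, rt
Reagents that add atoms: 1-chloro-N,N,2-trimethylpropenylamine, CC(C)=C(Cl)N(C)C (supplies Cl)
Why: this forms the acid chloride under neutral conditions (no HCl), so the MOM groups are untouched.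

**Step 12**
Reactants: 11; 15
Product: 16, protected mitorubrinic acid (the C7 aroyl ester)
Conditions: 15 (3 equiv), DMAP (2 equiv), pyridine, CH2Cl2, 0 °C → rt
Reagents that add atoms: none
Why: DMAP-catalysed O-acylation of the tertiary alcohol through an acylpyridinium. No bond to the stereocentre is broken and C7 has no H, so the configuration is retained.

**Step 13**
Reactants: 16
Product: 17, mitorubrinic acid
Conditions: TFA/CH2Cl2 (1:1), 0 °C → rt, 2 h
Reagents that add atoms: none
Why: acidolysis removes the tert-butyl ester and both MOM ethers in one operation, leaving the acid-stable azaphilone and the aryl ester intact.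

## Consistency checks
- The core in 17 is a bicyclic pyran fused to a 6,8-dione with C7 bearing CH3 and the orsellinoyl ester.
- The C3 side chain is (E)-CH=CH-CO2H.
- The orsellinate is 2,4-dihydroxy-6-methylbenzoyl.
- The single stereocentre is (R) at C7, set in Step 8 and unchanged in Steps 12 and 13.

## Compound list
1 | 2,6-dimethoxytoluene | COc1cccc(OC)c1C | starting material
2 | 2,4-dimethoxy-3-methylbenzaldehyde | COc1ccc(C=O)c(OC)c1C | intermediate
3 | 6-iodo-2,4-dimethoxy-3-methylbenzaldehyde | COc1cc(I)c(C=O)c(OC)c1C | intermediate
4 | 2,4-dihydroxy-6-iodo-3-methylbenzaldehyde | Cc1c(O)cc(I)c(C=O)c1O | intermediate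
5 | 3-(trimethylsilyl)propynal | C[Si](C)(C)C#CC=O | starting material
6 | tert-butyl (triphenylphosphoranylidene)acetate | CC(C)(C)OC(=O)C=P(c1ccccc1)(c1ccccc1)c1ccccc1 | starting material
7 | tert-butyl (E)-5-TMS-pent-2-en-4-ynoate | C[Si](C)(C)C#C/C=C/C(=O)OC(C)(C)C | intermediate
8 | tert-butyl (E)-pent-2-en-4-ynoate | C#C/C=C/C(=O)OC(C)(C)C | intermediate
9 | o-alkynyl benzaldehyde enynoate | Cc1c(O)cc(C#C/C=C/C(=O)OC(C)(C)C)c(C=O)c1O | intermediate
10 | 8-hydroxy-7-methyl-isochromen-6-one acrylate (tert-butyl ester) | O=C1C=C2C=C(/C=C/C(=O)OC(C)(C)C)OC=C2C(O)=C1C | intermediate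
11 | (7R)-7-hydroxy azaphilone tert-butyl ester | O[C@]1(C)C(=O)C=C2C=C(/C=C/C(=O)OC(C)(C)C)OC=C2C1=O | intermediate
12 | orsellinic acid | Cc1cc(O)cc(O)c1C(=O)O | starting material
13 | tris-MOM orsellinate | COCOC(=O)c1c(C)cc(OCOC)cc1OCOC | intermediate
14 | 2,4-bis(MOM-oxy)-6-methylbenzoic acid | COCOc1cc(C)c(C(=O)O)c(OCOC)c1 | intermediate
15 | 2,4-bis(MOM-oxy)-6-methylbenzoyl chloride | COCOc1cc(C)c(C(=O)Cl)c(OCOC)c1 | intermediate
16 | protected mitorubrinic acid | COCOc1cc(C)c(C(=O)O[C@]2(C)C(=O)C=C3C=C(/C=C/C(=O)OC(C)(C)C)OC=C3C2=O)c(OCOC)c1 | intermediate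
17 | mitorubrinic acid | Cc1cc(O)cc(O)c1C(=O)O[C@]1(C)C(=O)C=C2C=C(/C=C/C(=O)O)OC=C2C1=O | target

## Totals
Total steps: 13. Longest linear sequence: 8 (1 → 2 → 3 → 4 → 9 → 10 → 11 → 16 → 17, i.e. Steps 1, 2, 3, 6, 7, 8, 12, 13).

## Three steps most likely to fail
1. **Step 7, Ag-catalysed cyclisation.** The electron-poor enynoate may favour 5-exo closure (an isobenzofuran) over 6-endo closure. Fallback: couple propargyl aldehyde diethyl acetal instead in Step 6, cyclise, hydroxylate and acylate as before. Then hydrolyse the acetal to the C3-aldehyde and build the (E)-acrylate by Wittig reaction with 6, so the acid side chain is made after the core.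
2. **Step 8, enantioselective C7 hydroxylation.** Yield or ee may be poor, or the sense of induction may be wrong. Fallback: enzymatic hydroxylation of 10 with an FAD-dependent azaphilone hydroxylase (TropB/AzaH type). Alternatively, do a racemic hydroxylation and resolve by chiral HPLC.
3. **Step 12, acylation.** A hindered 2,6-disubstituted acid chloride must react with a tertiary, electron-poor alcohol. Fallback: oxidatively acyloxylate 10 directly, with PhI(O2CAr)2 made from 14 and PhI(OAc)2 installing the C7 oxygen and the aryl ester together. This gives the racemate, which is resolved by chiral HPLC.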